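A plateau with both reagents still present tempts one to write an equilibrium constant, yet a dead catalyst stops a flask just as flatly.

the same everywhere: substrate 0.40 M; free catalyst 4.4 mM

|  | coupling partner | second catalyst | temperature | remark | time |
|---|---|---|---|---|---|
| south-east | 0.80 M | 3 mM | 0 °C | the very flask that is asked about, followed so far |  |
| south | 0.80 M | 3 mM | 6 °C | run made earlier |  |
| flask | 0.800 M | 3.0 mM | 0 °C |  | 8.0 d |

| run | time / d | target / % |
|---|---|---|
| south-east | 0.417 | 34 |
| south-east | 1.25 | 58 |
| south-east | 2.00 | 63 |
| south-east | 3.00 | 69 |
| south-east | 5.00 | 65 |
| south | 0.417 | 40 |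
| south | 1.25 | 56 |
| south | 2.00 | 57 |
| south | 3.00 | 58 |
| south | 5.00 | 53 |

(standard deviation of a reading: 2 percentage points)

- beta: change nothing and wait 15 d more
- delta: at 8.0 d take out 90 % of the target then present, then wait 15 d
- eta: at 8.0 d raise the temperature by 25 K, then wait 15 d
- zeta: at 8.0 d add free catalyst, 50.0 % of the amount charged, then wait 15 d
- gamma: at 8.0 d add coupling partner, 50.0 % of the amount charged, then wait 15 d

- target taken out counts as made
- "the catalyst" is free catalyst with its forms; second catalyst is a second catalyst
- additions bring no volume worth counting

1. target, in percent of the substrate first charged, at 8.0 d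
2. the option that brings most further target ("none" if no option brings more than 2 percentage points) (beta / delta / eta / zeta / gamma / none)
3. target present, with what was taken out counted in, in percent of the substrate first charged, after eta
4. target present, with what was taken out counted in, in percent of the substrate first charged, after zeta

Read the south-east run as first order in substrate, with all substrate lost counted as target. Its pseudo-first-order constant is 0.996 /d over the first interval but 0.543 /d over the next, so something besides substrate is falling. But an approach to equilibrium bends the same way. The warmer south run reads 1.23 /d at first, faster than the south-east run, yet its readings level lower, near 56.0 % against 65.7 %. These readings separate neither view, so this reckoning simply bets on a dying catalyst.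

On that bet the useful quantity is the catalyst dose D = 1.07, the natural logarithm of substrate charged over substrate left at the stop. For a first-order substrate and a fixed catalyst lifetime, D grows in proportion to the catalyst charged. So this reckoning keeps the asked flask near 65.7 % under beta, delta, eta and gamma, none of which adds catalyst, while zeta adds 50.0 % of D to the remaining substrate and reaches 79.9 %.

The forecast parts from this with 63 %, delta, 27 % after eta and 58 % after zeta, holding: “Extra catalyst moves no equilibrium”.

The simulation gives 64.9 %, zeta, 64.9 % after eta and 83.8 % after zeta.

    coupling partner + free catalyst → spent catalyst (k = 0.171 /M/h, Ea = 62.0 kJ/mol)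
    coupling partner + catalyst intermediate → second catalyst + target (k = 35.7 /M/h, Ea = 42.0 kJ/mol)
    substrate + free catalyst ⇌ free catalyst + open intermediate (K = 0.330, k = 66.2 /M/h, Ea = 39.0 kJ/mol, ΔH = 6.00 kJ/mol)
    substrate + open intermediate → side product (k = 0.0317 /M/h, Ea = 60.0 kJ/mol)
    second catalyst + open intermediate ⇌ catalyst intermediate (K = 4.30 /M, k = 1220 /M/h, Ea = 52.0 kJ/mol, ΔH = −12.0 kJ/mol)
    (constants at 0 °C)

In the asked flask, free catalyst had fallen to 10.9 % of its charge at 0.800 d, with target at 50.8 %. At 4.00 d free catalyst stood at 0.00852 % and target at 64.8 %, and at 8.00 d 31.4 % of the substrate was still present. That substrate gives the asked flask D = 1.16, so zeta reckons 82.4 % of the substrate turned, against 83.8 % as target. Scaled to the neighbour flask with 2.60 mM free catalyst, D reckons 50.5 % of the substrate left, more than the 42 % that flask holds.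

The data stem from a simulated flask for substances that don't exist.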